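## Structural features

The target is a eudesmane (eudesmane numbering is used throughout): a trans-fused decalin whose ring A (C1–C5, C10) holds a trisubstituted C3=C4 alkene with the C15 oxymethylene on C4. The saturated ring B (C5–C10) carries at C7 an α-substituted acrylate (C11=C13 methylene, C12 methyl ester). C15 is esterified with (E)-p-coumaric acid, whose phenol is free. There are three stereocentres: C5 (H) and C10 (quaternary, methyl C14) are adjacent and trans, and C7 lies 1,3 to C5 and 1,4 to C10, with its side chain equatorial and cis to the axial C14. Fragile groups are the acrylate (Michael and radical acceptor, able to slip into the C7=C11 position), the allylic C15 ester (ionisable, open to SN2′), the free phenol, and the C3=C4 alkene, which must not drift to C4=C5. The real difficulty is the quaternary C10: its methyl must be cis to the C7 substituent and trans to H5, the opposite of what axial alkylation of a C10 enolate delivers, and the C3=C4/C15–O array must sit regiospecifically next to the C5 methine. The key step exploits the fact that C10 bears a methyl group and adjoins an unfunctionalised C9 methylene in ring B. A C9=C10 alkene is therefore a latent tertiary C10 radical, and the C1–C2–C3 segment of ring A, with C3 at the ketone level, is its tethered acceptor.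

## Logic of the disconnections

18 ⇒ 16 + 17. The C15–O acyl bond is cut first because it is the most labile bond and joins the only fragment with a free phenol. The gain is that 16 is a plain sesquiterpene alcohol and 17 is purchased. The forward step must activate the alcohol of 16, not the acid of 17, so that the phenol of 17 needs no protection, and must substitute at C15 without allylic transposition.

16 ⇒ 15 ⇒ 14 ⇒ 13. The C11–C12 bond is cut, the ester carbon being taken out as carbon monoxide and methanol, which traces the acrylate of 16 to the enol triflate group of 15 and then to the acetyl group of 13. The C15 alcohol is carried back to the ethyl ester group of 14. The order matters: the C15 ester is reduced while C7 bears the triflate, before the C12 ester exists, so the two esters never need to be told apart. The demand is kinetic enolisation of 13 at the methyl group and a hydride reduction of 14 that leaves the triflate alone.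

13 ⇒ 12 ⇒ 11 ⇒ 10. The C3=C4 alkene and the C15 carbon are traced to the cyclic β-keto ester array of 10: the acetyl group of 13 is masked as the dioxolane of 12, and the enoate of 12 comes from 11, the enol triflate of 10. This is regiospecific because only C4, between the two carbonyls of 10, enolises, so both the alkene position and the C15 oxidation level come from one functional array. The demand is a triflate reduction of 11 that does not touch the acetal.

10 ⇒ 9 (key). The C10–C1 bond is cut. Ring A opens, the quaternary centre becomes one end of a trisubstituted C9=C10 alkene, and C1–C3 become a vinyl ketone. A bicycle with three stereocentres is reduced to a monocycle with two. The forward step must put hydrogen on C9, bond C10 to C1 in the 6-endo mode, and do so on the face that gives the trans ring fusion.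

9 ⇒ 8 ⇒ 7. The C3–C4 bond is cut as an ester aldol with a three-carbon enal, followed by oxidation of the carbinol of 8. The gain is the plain acetic ester side chain on C5 of 7. The demand is 1,2-addition to the enal and a substrate free of other acidic or electrophilic carbonyls, hence the acetal in 7.

7 ⇒ 6 ⇒ 4. The dioxolane of 7 goes back to the acetyl group of 6 and this to the isopropenyl group of 4, with the methylene carbon of that group lost. The isopropenyl group cannot be kept because it would take the hydrogen atom meant for C9=C10 in the key step. The demand is cleavage of the 1,1-disubstituted alkene of 4 in the presence of the ring alkene.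

4 ⇒ 2 ⇒ 1. The C4–C5 bond is cut as a [3,3] shift of 3, which is formed in the flask from 2. This moves the alkene to C9=C10 where the key step needs it, and it copies the C–O configuration of 2 onto C5. 2 comes from 1 by 1,2-reduction. The demand is the cis alcohol and a strictly suprafacial shift.

## Other disconnections considered

Alternative 1: Cut C10–C1 and C4=C5 (Robinson annulation), the first plan that comes to mind. Forward, the enolate of (2R,5R)-dihydrocarvone A1 adds to a vinyl ketone and the adduct condenses to the enone A2. The ground against it is stereoelectronic: axial attack on the A1 enolate with the isopropenyl group equatorial places the new C10–C1 bond cis to the C7 substituent. That leads toward the C10 epimer A3, not A2, unless a chiral amine auxiliary overrides it. C5 is also left sp2 and would have to be reset by dissolving-metal reduction, the C3 carbonyl would have to be turned into the C3=C4 alkene against the enolisation preference of a trans-fused 3-ketone, and C15 would need oxidation beside an isopropenyl group. The chosen plan sets C5 by sigmatropic transfer and makes the C10–C1 bond equatorially.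

Alternative 2: Cut C5–C10 across a ten-membered ring (transannular, biomimetic). Forward, protonation of the C1=C10 alkene of the germacrene-type triene A4 gives the C10 cation, which is attacked across the ring by C5 of the C4=C5 alkene; loss of H3 from the C4 cation would give 16 directly. The grounds against it are three. The C4 cation can lose a proton from C3, C5 or C15 with no element that favours C3, and it is destabilised by the C15 oxygen. The acid needed is hostile to the acrylate. The E,E-cyclodecadiene A4 with its oxidation pattern is harder to make than 16 itself, so step economy is poor.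

Alternative 3: Cut C5–C10 and C3–C4 in an acyclic chain (radical–polar crossover bicyclisation). Forward, hydrogen atom transfer to the C10=C14 methylene of the dienedial A5 gives the C10 radical, which closes ring B by 6-exo attack on the enal carbon C5. The resulting enolate then closes ring A by aldol addition to the C3 aldehyde to give A6, and dehydration would give the enal. This forms both rings at once, but the configuration of C10 would depend on which of two substituents of similar size (CH3 or CH2CH2CHO) sits axial on the radical carbon in the chair transition state, and no bias is expected. A5 also needs its own asymmetric synthesis of C7. In the chosen plan ring B is preformed and C5 controls C10 through the ring fusion.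

Key step: step 7

## Route

Step 1
Reactants: 1 (S)-(+)-carvone [(5S)-2-methyl-5-(prop-1-en-2-yl)cyclohex-2-en-1-one]
Product: 2 (1S,5S)-2-methyl-5-(prop-1-en-2-yl)cyclohex-2-en-1-ol (cis-carveol)
Conditions: NaBH4, CeCl3·7H2O, MeOH, 0 °C
Reagents that add atoms: none
Why: Luche 1,2-reduction; axial hydride delivery to the enone with the isopropenyl group equatorial should give the cis (diequatorial) allylic alcohol, whose C–O stereocentre is the one later copied onto C5.

Step 2
Reactants: 2 (1S,5S)-2-methyl-5-(prop-1-en-2-yl)cyclohex-2-en-1-ol (cis-carveol)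
Product: 4 ethyl 2-[(1S,5R)-2-methyl-5-(prop-1-en-2-yl)cyclohex-2-en-1-yl]acetate, via ketene acetal 3 (not isolated)
Conditions: MeC(OEt)3 (6 equiv), EtCO2H (0.1 equiv), sealed tube, 170 °C
Reagents that add atoms: triethyl orthoacetate (CC(OCC)(OCC)OCC)
Why: Johnson–Claisen rearrangement; the suprafacial [3,3] shift forms the C4–C5 bond on the face of the departing C–O bond, so the acetate arm ends cis to the C7 substituent, and the alkene moves to C9=C10.

Step 3
Reactants: 4 ethyl 2-[(1S,5R)-2-methyl-5-(prop-1-en-2-yl)cyclohex-2-en-1-yl]acetate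
Product: 6 ethyl 2-[(1S,5R)-5-acetyl-2-methylcyclohex-2-en-1-yl]acetate, via diol 5 (not isolated)
Conditions: OsO4 (2 mol %), NaIO4 (4 equiv), 2,6-lutidine (2 equiv), 1,4-dioxane/H2O 3:1, rt
Reagents that add atoms: osmium tetroxide (O=[Os](=O)(=O)=O); sodium periodate ([Na+].[O-]I(=O)(=O)=O)
Why: Lemieux–Johnson cleavage: OsO4 delivers the two oxygens of diol 5 and is regenerated by NaIO4, which then cleaves the diol to the methyl ketone; osmylation should select the unhindered 1,1-disubstituted isopropenyl alkene over the trisubstituted ring alkene flanked by the C5 stereocentre.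

Step 4
Reactants: 6 ethyl 2-[(1S,5R)-5-acetyl-2-methylcyclohex-2-en-1-yl]acetate
Product: 7 ethyl 2-[(1S,5R)-2-methyl-5-(2-methyl-1,3-dioxolan-2-yl)cyclohex-2-en-1-yl]acetate
Conditions: HOCH2CH2OH (3 equiv), PPTS (0.1 equiv), benzene, reflux, Dean–Stark
Reagents that add atoms: ethylene glycol (OCCO)
Why: Standard dioxolane formation masks the future C11 ketone against the amide base of step 5; C7 is enolisable here but the cis-diequatorial arrangement is the thermodynamic one, so its configuration should hold.

Step 5
Reactants: 7 ethyl 2-[(1S,5R)-2-methyl-5-(2-methyl-1,3-dioxolan-2-yl)cyclohex-2-en-1-yl]acetate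
Product: 8 ethyl 3-hydroxy-2-[(1S,5R)-2-methyl-5-(2-methyl-1,3-dioxolan-2-yl)cyclohex-2-en-1-yl]pent-4-enoate (diastereomers at the two new chain centres)
Conditions: LiN(i-Pr)2 (1.1 equiv), THF, −78 °C; acrolein (1.3 equiv), −78 °C; aq NH4Cl
Reagents that add atoms: acrolein (C=CC=O)
Why: Ester enolate aldol addition (1,2-addition to the enal at low temperature) forms the C3–C4 bond and brings in C1–C3; the two new stereocentres need no control because both carbons become sp2 later.

Step 6
Reactants: 8 ethyl 3-hydroxy-2-[(1S,5R)-2-methyl-5-(2-methyl-1,3-dioxolan-2-yl)cyclohex-2-en-1-yl]pent-4-enoate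
Product: 9 ethyl 2-[(1S,5R)-2-methyl-5-(2-methyl-1,3-dioxolan-2-yl)cyclohex-2-en-1-yl]-3-oxopent-4-enoate
Conditions: Dess–Martin periodinane (1.3 equiv), CH2Cl2, 0 °C to rt; used at once in step 7
Reagents that add atoms: none
Why: Dess–Martin oxidation of the allylic carbinol gives the vinyl β-keto ester (a Nazarov-type reagent) under non-basic conditions that should not trigger Michael oligomerisation.

Step 7
Reactants: 9 ethyl 2-[(1S,5R)-2-methyl-5-(2-methyl-1,3-dioxolan-2-yl)cyclohex-2-en-1-yl]-3-oxopent-4-enoate
Product: 10 ethyl (4aS,7R,8aS)-4a-methyl-7-(2-methyl-1,3-dioxolan-2-yl)-2-oxodecahydronaphthalene-1-carboxylate (keto/enol mixture of C1 epimers)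
Conditions: Fe(acac)3 (0.3 equiv), PhSiH3 (2.5 equiv), EtOH/HOCH2CH2OH 5:1, 0.02 M, slow addition of 9, 60 °C
Reagents that add atoms: none
Why: This is the iron-hydride reductive olefin coupling run intramolecularly (a hydrogen-atom-transfer-initiated Giese cyclisation): the hydride formed from Fe(acac)3 and PhSiH3 transfers a hydrogen atom to C9 of the electron-rich trisubstituted alkene and leaves the tertiary radical at C10, so the carbon that would otherwise be the cationic site becomes a nucleophile. The radical adds to the terminal carbon C1 of the vinyl ketone, and the α-keto radical is reduced by divalent iron to the enolate and protonated by EtOH, which returns trivalent iron. Ring A closes in the 6-endo-trig mode, since 5-exo attack at C2 would leave an unstabilised primary radical and run against the polarity of the acceptor. The one new stereocentre that matters, C10, is controlled by C5: with the C5 chain equatorial on the ring B chair (held there by the equatorial C7 substituent), C1 should reach C10 through a chair-like transition state that makes the new bond equatorial, as in radical polyene cyclisations, so the ring fusion should be trans and the C14 methyl axial and cis to the C7 group. The selectivities needed are hydrogen transfer to the alkyl-substituted alkene in preference to the electron-poor vinyl ketone (secured by the polarity of the hydride and by dilution) and equatorial closure (secured by the locked chair); the configuration at C4 is irrelevant because that carbon is enolised in step 8.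

Step 8
Reactants: 10 ethyl (4aS,7R,8aS)-4a-methyl-7-(2-methyl-1,3-dioxolan-2-yl)-2-oxodecahydronaphthalene-1-carboxylate
Product: 11 ethyl (4aS,7R,8aR)-4a-methyl-7-(2-methyl-1,3-dioxolan-2-yl)-2-{[(trifluoromethyl)sulfonyl]oxy}-3,4,4a,5,6,7,8,8a-octahydronaphthalene-1-carboxylate
Conditions: NaH (1.2 equiv), THF, 0 °C; PhNTf2 (1.2 equiv), 0 °C to rt
Reagents that add atoms: N-phenylbis(trifluoromethanesulfonimide) (O=S(=O)(N(c1ccccc1)S(=O)(=O)C(F)(F)F)C(F)(F)F)
Why: O-sulfonylation of the β-keto ester enolate; only C4 lies between the two carbonyls, so the alkene is fixed at C3=C4 and cannot form toward C2.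

Step 9
Reactants: 11 ethyl (4aS,7R,8aR)-4a-methyl-7-(2-methyl-1,3-dioxolan-2-yl)-2-{[(trifluoromethyl)sulfonyl]oxy}-3,4,4a,5,6,7,8,8a-octahydronaphthalene-1-carboxylate
Product: 12 ethyl (4aR,7R,8aR)-4a-methyl-7-(2-methyl-1,3-dioxolan-2-yl)-3,4,4a,5,6,7,8,8a-octahydronaphthalene-1-carboxylate
Conditions: Pd(OAc)2 (5 mol %), PPh3 (10 mol %), HCO2H (2 equiv), n-Bu3N (3 equiv), DMF, 60 °C
Reagents that add atoms: none
Why: Formate reduction of a vinyl triflate catalysed by zerovalent palladium (oxidative addition, formate exchange, loss of CO2, reductive elimination) replaces the triflate by hydrogen without moving the alkene; the buffered medium should spare the acetal.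

Step 10
Reactants: 12 ethyl (4aR,7R,8aR)-4a-methyl-7-(2-methyl-1,3-dioxolan-2-yl)-3,4,4a,5,6,7,8,8a-octahydronaphthalene-1-carboxylate
Product: 13 ethyl (4aR,7R,8aR)-7-acetyl-4a-methyl-3,4,4a,5,6,7,8,8a-octahydronaphthalene-1-carboxylate
Conditions: 1 M aq HCl/THF 1:4, rt
Reagents that add atoms: water (O)
Why: Acid hydrolysis of the dioxolane frees the methyl ketone; the equatorial acetyl group on the trans-decalin is the thermodynamic epimer, so acid enolisation cannot erode C7.

Step 11
Reactants: 13 ethyl (4aR,7R,8aR)-7-acetyl-4a-methyl-3,4,4a,5,6,7,8,8a-octahydronaphthalene-1-carboxylate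
Product: 14 ethyl (4aR,7R,8aR)-4a-methyl-7-{1-[(trifluoromethanesulfonyl)oxy]ethenyl}-3,4,4a,5,6,7,8,8a-octahydronaphthalene-1-carboxylate
Conditions: KN(SiMe3)2 (1.1 equiv), THF, −78 °C; PhNTf2 (1.2 equiv), −78 to 0 °C
Reagents that add atoms: N-phenylbis(trifluoromethanesulfonimide) (O=S(=O)(N(c1ccccc1)S(=O)(=O)C(F)(F)F)C(F)(F)F)
Why: Kinetic deprotonation of the methyl ketone at the unhindered CH3 (rather than at the C7 methine or the γ-position of the enoate) and O-triflation give the terminal enol triflate that defines the C11=C13 methylene.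

Step 12
Reactants: 14 ethyl (4aR,7R,8aR)-4a-methyl-7-{1-[(trifluoromethanesulfonyl)oxy]ethenyl}-3,4,4a,5,6,7,8,8a-octahydronaphthalene-1-carboxylate
Product: 15 1-[(2R,4aR,8aR)-8-(hydroxymethyl)-4a-methyl-1,2,3,4,4a,5,6,8a-octahydronaphthalen-2-yl]ethenyl trifluoromethanesulfonate
Conditions: i-Bu2AlH (2.5 equiv), CH2Cl2, −78 °C; aq KNaC4H4O6
Reagents that add atoms: none
Why: 1,2-Reduction of the conjugated ester to the allylic alcohol; the vinyl triflate is inert to the aluminium hydride at low temperature, and doing this reduction before the C12 ester exists avoids any need to distinguish two esters.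

Step 13
Reactants: 15 1-[(2R,4aR,8aR)-8-(hydroxymethyl)-4a-methyl-1,2,3,4,4a,5,6,8a-octahydronaphthalen-2-yl]ethenyl trifluoromethanesulfonate
Product: 16 methyl 2-[(2R,4aR,8aR)-8-(hydroxymethyl)-4a-methyl-1,2,3,4,4a,5,6,8a-octahydronaphthalen-2-yl]prop-2-enoate
Conditions: Pd(OAc)2 (5 mol %), dppp (6 mol %), CO (1 atm), MeOH/DMF 1:4, Et3N (2 equiv), 50 °C
Reagents that add atoms: carbon monoxide ([C-]#[O+]); methanol (CO)
Why: Palladium-catalysed methoxycarbonylation of the vinyl triflate (oxidative addition, CO insertion, methanolysis of the acyl palladium) builds the α-substituted acrylate in one step; a free allylic alcohol is not ionised by zerovalent palladium and methanol is present in large excess over it.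

Step 14
Reactants: 16 methyl 2-[(2R,4aR,8aR)-8-(hydroxymethyl)-4a-methyl-1,2,3,4,4a,5,6,8a-octahydronaphthalen-2-yl]prop-2-enoate; 17 (E)-p-coumaric acid [(2E)-3-(4-hydroxyphenyl)prop-2-enoic acid]
Product: 18 methyl 2-[(2R,4aR,8aR)-8-({[(2E)-3-(4-hydroxyphenyl)prop-2-enoyl]oxy}methyl)-4a-methyl-1,2,3,4,4a,5,6,8a-octahydronaphthalen-2-yl]prop-2-enoate (target)
Conditions: PPh3 (1.5 equiv), DIAD (1.5 equiv), 17 (1.5 equiv), THF, 0 °C to rt
Reagents that add atoms: none
Why: Mitsunobu esterification activates the primary allylic alcohol, and the far more acidic carboxylic acid of 17, not its phenol, supplies the nucleophile, so no phenol protection is needed; substitution at the primary carbon should outrun SN2′ attack at the ring carbon C3.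

## Compound list

1 | (S)-(+)-carvone, (5S)-2-methyl-5-(prop-1-en-2-yl)cyclohex-2-en-1-one | CC1=CC[C@@H](CC1=O)C(C)=C | starting material
2 | (1S,5S)-2-methyl-5-(prop-1-en-2-yl)cyclohex-2-en-1-ol (cis-carveol) | CC1=CC[C@@H](C[C@@H]1O)C(C)=C | intermediate
3 | 1-ethoxyvinyl ether of 2 (mixed ketene acetal, 1S,5S) | CC1=CC[C@@H](C[C@@H]1OC(=C)OCC)C(C)=C | intermediate (not isolated)
4 | ethyl 2-[(1S,5R)-2-methyl-5-(prop-1-en-2-yl)cyclohex-2-en-1-yl]acetate (side chains cis) | CCOC(=O)C[C@H]1C(C)=CC[C@H](C1)C(C)=C | intermediate
5 | ethyl 2-[(1S,5R)-5-(1,2-dihydroxypropan-2-yl)-2-methylcyclohex-2-en-1-yl]acetate (both carbinol epimers) | CCOC(=O)C[C@H]1C(C)=CC[C@H](C1)C(C)(O)CO | intermediate (not isolated)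
6 | ethyl 2-[(1S,5R)-5-acetyl-2-methylcyclohex-2-en-1-yl]acetate | CCOC(=O)C[C@H]1C(C)=CC[C@H](C1)C(C)=O | intermediate
7 | ethyl 2-[(1S,5R)-2-methyl-5-(2-methyl-1,3-dioxolan-2-yl)cyclohex-2-en-1-yl]acetate | CCOC(=O)C[C@H]1C(C)=CC[C@H](C1)C1(C)OCCO1 | intermediate
8 | ethyl 3-hydroxy-2-[(1S,5R)-2-methyl-5-(2-methyl-1,3-dioxolan-2-yl)cyclohex-2-en-1-yl]pent-4-enoate | CCOC(=O)C(C(O)C=C)[C@H]1C(C)=CC[C@H](C1)C1(C)OCCO1 | intermediate
9 | ethyl 2-[(1S,5R)-2-methyl-5-(2-methyl-1,3-dioxolan-2-yl)cyclohex-2-en-1-yl]-3-oxopent-4-enoate | CCOC(=O)C(C(=O)C=C)[C@H]1C(C)=CC[C@H](C1)C1(C)OCCO1 | intermediate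
10 | ethyl (4aS,7R,8aS)-4a-methyl-7-(2-methyl-1,3-dioxolan-2-yl)-2-oxodecahydronaphthalene-1-carboxylate (trans-fused) | CC1(OCCO1)[C@@H]1CC[C@@]2(C)CCC(=O)C(C(=O)OCC)[C@@H]2C1 | intermediate
11 | ethyl (4aS,7R,8aR)-4a-methyl-7-(2-methyl-1,3-dioxolan-2-yl)-2-{[(trifluoromethyl)sulfonyl]oxy}-3,4,4a,5,6,7,8,8a-octahydronaphthalene-1-carboxylate | CC1(OCCO1)[C@@H]1CC[C@@]2(C)CCC(OS(=O)(=O)C(F)(F)F)=C(C(=O)OCC)[C@@H]2C1 | intermediate
12 | ethyl (4aR,7R,8aR)-4a-methyl-7-(2-methyl-1,3-dioxolan-2-yl)-3,4,4a,5,6,7,8,8a-octahydronaphthalene-1-carboxylate | CC1(OCCO1)[C@@H]1CC[C@@]2(C)CCC=C(C(=O)OCC)[C@@H]2C1 | intermediate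
13 | ethyl (4aR,7R,8aR)-7-acetyl-4a-methyl-3,4,4a,5,6,7,8,8a-octahydronaphthalene-1-carboxylate | CC(=O)[C@@H]1CC[C@@]2(C)CCC=C(C(=O)OCC)[C@@H]2C1 | intermediate
14 | ethyl (4aR,7R,8aR)-4a-methyl-7-{1-[(trifluoromethanesulfonyl)oxy]ethenyl}-3,4,4a,5,6,7,8,8a-octahydronaphthalene-1-carboxylate | C=C(OS(=O)(=O)C(F)(F)F)[C@@H]1CC[C@@]2(C)CCC=C(C(=O)OCC)[C@@H]2C1 | intermediate
15 | 1-[(2R,4aR,8aR)-8-(hydroxymethyl)-4a-methyl-1,2,3,4,4a,5,6,8a-octahydronaphthalen-2-yl]ethenyl trifluoromethanesulfonate | C=C(OS(=O)(=O)C(F)(F)F)[C@@H]1CC[C@@]2(C)CCC=C(CO)[C@@H]2C1 | intermediate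
16 | methyl 2-[(2R,4aR,8aR)-8-(hydroxymethyl)-4a-methyl-1,2,3,4,4a,5,6,8a-octahydronaphthalen-2-yl]prop-2-enoate | C=C(C(=O)OC)[C@@H]1CC[C@@]2(C)CCC=C(CO)[C@@H]2C1 | intermediate
17 | (E)-p-coumaric acid, (2E)-3-(4-hydroxyphenyl)prop-2-enoic acid | OC(=O)/C=C/c1ccc(O)cc1 | starting material
18 | methyl 2-[(2R,4aR,8aR)-8-({[(2E)-3-(4-hydroxyphenyl)prop-2-enoyl]oxy}methyl)-4a-methyl-1,2,3,4,4a,5,6,8a-octahydronaphthalen-2-yl]prop-2-enoate | C=C(C(=O)OC)[C@@H]1CC[C@@]2(C)CCC=C(COC(=O)/C=C/c3ccc(O)cc3)[C@@H]2C1 | target

## Step count and least certain steps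

Total step count: 14. Longest linear sequence: 14 steps (1 to 18); 17 is used as purchased.

Step 7 (key step). The most likely failure is that the iron hydride reduces or oligomerises the vinyl ketone of 9, or that the β-keto ester binds iron, before hydrogen is transferred to the hindered trisubstituted alkene. A second possibility is partial axial closure, which would erode the trans ring fusion. The fallback sets out from 7 and returns at 12, closing ring A by olefination instead of by the radical step. 7 is C-phosphorylated (LiN(i-Pr)2 2.2 equiv, ClP(O)(OEt)2, THF, −78 °C to rt) to ethyl 2-(diethoxyphosphoryl)-2-[(1R,5R)-2-methyl-5-(2-methyl-1,3-dioxolan-2-yl)cyclohex-2-en-1-yl]acetate F1. F1 is joined to acrolein in an intermolecular hydrogen-atom-transfer Giese addition (Fe(acac)3, PhSiH3, EtOH, 60 °C, acrolein in excess), in which approach anti to the bulky C5 substituent should give ethyl 2-(diethoxyphosphoryl)-2-[(1R,2S,5R)-2-methyl-5-(2-methyl-1,3-dioxolan-2-yl)-2-(3-oxopropyl)cyclohexyl]acetate F2. Intramolecular Horner–Wadsworth–Emmons olefination (LiCl, DBU, MeCN) then forms C3=C4 and gives 12, bypassing 9, 10 and 11.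

Step 2. The reactive conformer of 2 needs a pseudoaxial C–O bond and hence an axial isopropenyl group, so the rearrangement may be slow enough for acid-promoted ionisation or dehydration of the allylic alcohol to compete at 170 °C. The fallback sets out from 2 and returns at 4 by the anionic, low-temperature variant. 2 is acetylated (Ac2O, pyridine, DMAP) to (1S,5S)-2-methyl-5-(prop-1-en-2-yl)cyclohex-2-en-1-yl acetate F3. Ireland–Claisen rearrangement (LiN(i-Pr)2, Me3SiCl, THF, −78 to 60 °C, aqueous work-up) gives 2-[(1S,5R)-2-methyl-5-(prop-1-en-2-yl)cyclohex-2-en-1-yl]acetic acid F4, and alkylation (EtI, K2CO3, DMF) gives 4.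

Step 3. Site selectivity may be lost if osmylation also attacks the trisubstituted ring alkene. The fallback sets out from 1 and returns at 7, cleaving the isopropenyl group while the ring alkene is still deactivated as an enone. Ozonolysis of 1 (O3, CH2Cl2/MeOH, −78 °C; Me2S) gives (5S)-5-acetyl-2-methylcyclohex-2-en-1-one F5. Selective acetalisation of the saturated ketone (Me3SiOCH2CH2OSiMe3, Me3SiOTf cat., CH2Cl2, −78 °C) gives (5S)-2-methyl-5-(2-methyl-1,3-dioxolan-2-yl)cyclohex-2-en-1-one F6. Luche reduction gives (1S,5S)-2-methyl-5-(2-methyl-1,3-dioxolan-2-yl)cyclohex-2-en-1-ol F7, and Johnson–Claisen rearrangement of F7 (as in step 2, longer heating) gives 7.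

Step 14. The betaine may alkylate the phenol of 17 or of the product, substitution may occur with allylic transposition, or the phosphine may add to the acrylate. The fallback sets out from 17 and 16 and returns at 18 by acylating the alcohol with a protected acid. 17 is O-acetylated (Ac2O, pyridine; aqueous work-up) to (2E)-3-(4-acetoxyphenyl)prop-2-enoic acid F8. Carbodiimide coupling of F8 with 16 (EDC·HCl, DMAP, CH2Cl2) gives methyl 2-[(2R,4aR,8aR)-8-({[(2E)-3-(4-acetoxyphenyl)prop-2-enoyl]oxy}methyl)-4a-methyl-1,2,3,4,4a,5,6,8a-octahydronaphthalen-2-yl]prop-2-enoate F9. Brief methanolysis of the aryl acetate (K2CO3 0.1 equiv, MeOH, 0 °C) gives 18.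

## Further compounds

F1 | step 7 | ethyl 2-(diethoxyphosphoryl)-2-[(1R,5R)-2-methyl-5-(2-methyl-1,3-dioxolan-2-yl)cyclohex-2-en-1-yl]acetate | CCOC(=O)C(P(=O)(OCC)OCC)[C@H]1C(C)=CC[C@H](C1)C1(C)OCCO1
F2 | step 7 | ethyl 2-(diethoxyphosphoryl)-2-[(1R,2S,5R)-2-methyl-5-(2-methyl-1,3-dioxolan-2-yl)-2-(3-oxopropyl)cyclohexyl]acetate | CC1(OCCO1)[C@@H]1CC[C@@](C)(CCC=O)[C@@H](C1)C(C(=O)OCC)P(=O)(OCC)OCC
F3 | step 2 | (1S,5S)-2-methyl-5-(prop-1-en-2-yl)cyclohex-2-en-1-yl acetate | CC1=CC[C@@H](C[C@@H]1OC(C)=O)C(C)=C
F4 | step 2 | 2-[(1S,5R)-2-methyl-5-(prop-1-en-2-yl)cyclohex-2-en-1-yl]acetic acid | OC(=O)C[C@H]1C(C)=CC[C@H](C1)C(C)=C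
F5 | step 3 | (5S)-5-acetyl-2-methylcyclohex-2-en-1-one | CC1=CC[C@@H](CC1=O)C(C)=O
F6 | step 3 | (5S)-2-methyl-5-(2-methyl-1,3-dioxolan-2-yl)cyclohex-2-en-1-one | CC1=CC[C@@H](CC1=O)C1(C)OCCO1
F7 | step 3 | (1S,5S)-2-methyl-5-(2-methyl-1,3-dioxolan-2-yl)cyclohex-2-en-1-ol | CC1=CC[C@@H](C[C@@H]1O)C1(C)OCCO1
F8 | step 14 | (2E)-3-(4-acetoxyphenyl)prop-2-enoic acid | CC(=O)Oc1ccc(/C=C/C(O)=O)cc1
F9 | step 14 | methyl 2-[(2R,4aR,8aR)-8-({[(2E)-3-(4-acetoxyphenyl)prop-2-enoyl]oxy}methyl)-4a-methyl-1,2,3,4,4a,5,6,8a-octahydronaphthalen-2-yl]prop-2-enoate | C=C(C(=O)OC)[C@@H]1CC[C@@]2(C)CCC=C(COC(=O)/C=C/c3ccc(OC(C)=O)cc3)[C@@H]2C1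
A1 | alternative 1 | (2R,5R)-2-methyl-5-(prop-1-en-2-yl)cyclohexan-1-one (dihydrocarvone) | C[C@@H]1CC[C@H](CC1=O)C(C)=C
A2 | alternative 1 | (4aS,7R)-1,4a-dimethyl-7-(prop-1-en-2-yl)-4,4a,5,6,7,8-hexahydronaphthalen-2(3H)-one | C=C(C)[C@@H]1CC[C@@]2(C)CCC(=O)C(C)=C2C1
A3 | alternative 1 | (4aR,7R)-1,4a-dimethyl-7-(prop-1-en-2-yl)-4,4a,5,6,7,8-hexahydronaphthalen-2(3H)-one (C10 epimer of A2) | C=C(C)[C@@H]1CC[C@]2(C)CCC(=O)C(C)=C2C1
A4 | alternative 2 | methyl 2-[(1R,3Z,7E)-4-(hydroxymethyl)-8-methylcyclodeca-3,7-dien-1-yl]prop-2-enoate | C=C(C(=O)OC)[C@@H]1CC/C(C)=C/CC/C(CO)=C/C1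
A5 | alternative 3 | (2E,5R)-8-methylidene-5-(2-methyl-1,3-dioxolan-2-yl)undec-2-enedial | O=CCCC(=C)CC[C@H](C/C=C/C=O)C1(C)OCCO1
A6 | alternative 3 | (4aS,7R,8aS)-2-hydroxy-4a-methyl-7-(2-methyl-1,3-dioxolan-2-yl)decahydronaphthalene-1-carbaldehyde | CC1(OCCO1)[C@@H]1CC[C@@]2(C)CCC(O)C(C=O)[C@@H]2C1
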